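Atom labels follow flavone numbering throughout (O1, C2, C3, C4, C4a, C5–C8, C8a; ring A = benzo ring, ring C = pyranone, ring B = aryl group on C2), also for open-chain intermediates.

## Analysis of the target

Target 21 is a flavonol. A benzo ring (ring A: C4a, C5, C6, C7, C8, C8a) is fused to a 4-pyranone (ring C: O1, C2, C3, C4), and C2 carries a 4-hydroxyphenyl group (ring B); hydroxyl groups sit on C3, C5, C7 and C4', and C6 carries a 3-hydroxy-3-methylbutyl chain. The molecule is flat and achiral, so there is no stereocentre to set or to relate; the problem is purely constitutional. Ring A is pentasubstituted, with hydrogen only on C8. In any 1,3,5-trioxygenated benzene precursor, C6 and C8 are electronically almost alike, so substitution on a preformed ring A tends to give 6- and 8-isomers and also requires the two oxygens ortho to the acyl carbon to be told apart (one becomes O1, the other the C5 hydroxyl). The sensitive groups are the electron-rich phenols and the C3 enol, which oxidise easily, and above all the tertiary alcohol. Under acid the tertiary alcohol ionises and is trapped by the C5 or C7 oxygen as a 2,2-dimethylchromane, or it dehydrates, so the last steps must be neutral and all five hydroxyls are carried as benzyl ethers for one final hydrogenolysis. The plan rests on the fact that C5(O)–C6(alkyl)–C7(O)–C8(H) is the carbon chain of a 2-alkyl-3-oxobutanoate (ester carbon, α-carbon, ketone carbon, methyl carbon), while C4a and C8a carry an acyl group and a heteroatom, as the two sp carbons of a 1-haloalk-1-yn-3-one do. Ring A can therefore be assembled from two acyclic pieces by a (4+2) cycloaddition in which every substituent position follows from connectivity.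

## Retrosynthetic reasoning

Target 21 is first traced to its pentabenzyl ether 20. All five O–benzyl bonds (O3, O5, O7, O4' and the tertiary side-chain oxygen) are cut together, because one neutral hydrogenolysis is the only deprotection the tertiary carbinol between two phenols can be expected to tolerate. The forward step has to remove five benzyl groups without reducing the pyranone.

In 20 the O1–C8a bond is cut, which leads to the open-chain 1,3-diketone 19 with bromine on C8a. Cutting here, and not at O1–C2 as in a classical cyclodehydration, means a free phenol is never needed at C8a, so the two ortho oxygens of ring A never have to be differentiated: one is an ether from the outset and the other position is a halide. The forward reaction is an intramolecular copper-catalysed O-arylation by the enolate oxygen of the aroyl group.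

Diketone 19 is cut at C2–C3 into aryl ketone 17 and acid chloride 18. Ketone 17 has a single enolisable position, the benzyloxy-bearing CH2 that becomes C3, so the C3 oxygen is carried in from the start and the forward step is a C-acylation of that enolate.

Ketone 17 is the benzyl ether of phenol 16; only the O7–benzyl bond is cut. This places the same protecting group on every oxygen and, in the forward direction, also corrects any material in which C5 emerged as a free phenol.

The key disconnection cuts ring A of 16 at C4a–C5 and C8–C8a into diene 8 and bromoynone 13. These two bonds separate C5–C8, which carry the O/alkyl/O/H pattern of a 2-alkylacetoacetate, from C4a and C8a, which carry the acyl group and the bromine as the alkyne carbons of 13 do. The gain is that all six ring positions receive their substituents from the connectivity of acyclic precursors, so the 6- versus 8-alkyl question cannot arise, and bromine marks C8a for the later C–O bond. The forward reaction has to join the partners in the right orientation, eliminate the C5 silyloxy group to aromatise, and free the C7 phenol.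

Diene 8 is traced through silyl enol ether 7 to β-keto ester 6 by removal of two O-silyl groups; no skeletal bond is cut. Keto ester 6 is cut at the bond between C6 and the side chain into benzyl acetoacetate 5 and iodide 4, a standard enolate alkylation.

Iodide 4 comes from alcohol 3, and 3 from diol 1 through benzylidene acetal 2. The C–O bond of the acetal on the primary side is cut reductively, which puts the benzyl ether on the tertiary oxygen without any protecting-group exchange.

Bromoynone 13 is traced to silylalkyne 12 (C–Br for C–Si), and 12 is cut at the acyl–alkyne bond into Weinreb amide 10 and alkyne 11; amide 10 comes from acid chloride 9. The amide is preferred to a direct Lewis-acid acylation with 9, because α-alkoxy acid chlorides tend to decarbonylate under strong Lewis acids.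

## Alternatives that were turned down

Alternative 1: Aryne insertion into a carboxylic acid.
- Disconnection: C8a–O1 and C4a–C4 are cut together. Ring A becomes an aryne released from the ortho-silylaryl triflate A2 (3,5-bis(benzyloxy)-4-[3-(benzyloxy)-3-methylbutyl]-2-(trimethylsilyl)phenyl trifluoromethanesulfonate). The C4–C3–C2–ring B unit is the acid A3 ((2Z)-2-(benzyloxy)-3-[4-(benzyloxy)phenyl]prop-2-enoic acid).
- Forward key step: fluoride would release the aryne, the carboxylate oxygen would add at C8a, the aryl anion at C4a would attack the carboxyl carbon, and opening of the four-membered intermediate would give the 2'-hydroxychalcone A1 ((Z)-2-(benzyloxy)-3-[4-(benzyloxy)phenyl]-1-{2,4-bis(benzyloxy)-3-[3-(benzyloxy)-3-methylbutyl]-6-hydroxyphenyl}prop-2-en-1-one).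
- For: it is more convergent than the chosen route, since all carbons of rings B and C arrive in one step. The C5 benzyloxy group next to the aryne should direct the oxygen nucleophile to the distal carbon C8a, which is the orientation needed.
- Against: A2 is a hexasubstituted benzene whose substituents must be placed one by one on an existing ring, so the regiochemical problem of ring A is only moved into the precursor. Insertion competes with plain O-arylation when the aryl anion is protonated by the free acid. A1 is at the chalcone oxidation level, so an oxa-Michael closure and a dehydrogenation in the presence of electron-rich rings would still be needed.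
- Comparison: alternative 1 is shorter after its key step and stronger on convergence, but longer and less certain before it. The chosen strategy offers instead a ring A whose pattern is fixed by how acyclic pieces are joined, and it reaches the flavonol oxidation level directly.

Alternative 2: Wolff-triggered benzannulation on a pyranone.
- Disconnection: ring A is cut at C8–C8a, C7–C8, C5–C6 and C4a–C5, leaving a pyranone that already holds rings B and C. The partners are the diazoketone A5 (5-(benzyloxy)-6-[4-(benzyloxy)phenyl]-2-(diazoacetyl)-4H-pyran-4-one) and the siloxyalkyne A6 ({[5-(benzyloxy)-5-methylhex-1-yn-1-yl]oxy}tri(propan-2-yl)silane).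
- Forward key step: Wolff rearrangement of A5 would give a pyranonyl ketene, which would add to A6 in a (2+2) sense. The cyclobutenone would open to a dienylketene, and 6π electrocyclisation onto the pyranone double bond followed by tautomerisation would give A4 (3-(benzyloxy)-2-[4-(benzyloxy)phenyl]-6-[3-(benzyloxy)-3-methylbutyl]-5-hydroxy-7-[(triisopropylsilyl)oxy]-4H-chromen-4-one).
- For: four bonds form in one cascade, no halide and no copper step are needed, and C5–OH and C7–O–Si come out differentiated. On bond economy in the key step it is clearly stronger than the chosen route.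
- Against: the 6π closure has to use the C=C bond of a 4-pyranone, a cross-conjugated vinylogous ester of low reactivity, whereas the reaction type is established for carbocyclic vinyl and aryl ketenes. The pyranone chromophore absorbs where the diazoketone must be photolysed and can rearrange itself. A5 needs arylation of the pyranone and adjustment of its side arm before diazo transfer, and A6 needs an ynolate homologation and is hydrolytically labile, so the step count is not lower.
- Comparison: the chosen strategy makes fewer bonds in its key step, but does so with a polar cycloaddition of well-understood orientation and with precursors made by enolate and acetylide chemistry.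

Alternative 3: Carbene-catalysed benzoin closure.
- Disconnection: the C3–C4 bond of ring C is cut, giving the dialdehyde A8 (2-{3,5-bis(benzyloxy)-4-[3-(benzyloxy)-3-methylbutyl]-2-formylphenoxy}-2-[4-(benzyloxy)phenyl]acetaldehyde, racemic).
- Forward key step: a thiazolium-derived carbene would convert the aryl aldehyde into its acyl-anion equivalent, which would add to the aliphatic aldehyde. This would close ring C as the dihydroflavonol A7 (trans-5,7-bis(benzyloxy)-2-[4-(benzyloxy)phenyl]-6-[3-(benzyloxy)-3-methylbutyl]-3-hydroxy-2,3-dihydro-4H-chromen-4-one, racemic).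
- For: the step is catalytic, mild and metal-free, and it installs the C3 hydroxyl and C4 ketone together. On mildness it is stronger than the copper-mediated closure of the chosen route.
- Against: the required sense needs the carbene to attack the hindered, electron-rich 2,6-dioxygenated aryl aldehyde rather than the unhindered aliphatic one, and the opposite sense gives the isomeric acyloin. The α-aryloxy-α-aryl acetaldehyde in A8 enolises and oxidises easily. A7 is one oxidation level too low. Most important, A8 derives from a 3-alkyl-2,4,6-trioxygenated benzaldehyde in which the two ortho oxygens must be differentiated, so the 6- versus 8-alkyl problem is moved into the starting material and not solved.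
- Comparison: the chosen strategy answers exactly that problem by building ring A, at the price of a longer sequence to ring C.

Key step: step 10

Remarks on the chemistry:
- The double-bond geometry of 7 (expected as an E/Z mixture) and of the ketene acetal in 8 (drawn 1Z) has no consequence for the route.
- Compounds 2, 6, 14 and 19 each carry one stereocentre that is formed racemic and removed later.

## Route

Step 1
Reactants: 1 3-methylbutane-1,3-diol
Product: 2 4,4-dimethyl-2-phenyl-1,3-dioxane (racemic)
Conditions: PhCH(OMe)2, pyridinium p-toluenesulfonate (cat.), CH2Cl2, rt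
Reagents that add atoms: benzaldehyde dimethyl acetal, COC(OC)c1ccccc1
Why: Acid-catalysed transacetalisation closes the six-membered benzylidene acetal of the 1,3-diol; the mild acid spares the tertiary carbinol, and the acetal stereocentre is formed racemic and removed in step 2.

Step 2
Reactants: 2 4,4-dimethyl-2-phenyl-1,3-dioxane
Product: 3 3-(benzyloxy)-3-methylbutan-1-ol
Conditions: i-Bu2AlH, CH2Cl2, 0 °C → rt; aq. potassium sodium tartrate
Reagents that add atoms: none
Why: Regioselective reductive opening of a benzylidene acetal: the aluminium hydride binds the unhindered oxygen on the primary side, that C–O bond breaks, and hydride reduces the oxocarbenium ion left on the tertiary oxygen, so the benzyl ether should end on the hindered oxygen and the primary alcohol is freed.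

Step 3
Reactants: 3 3-(benzyloxy)-3-methylbutan-1-ol
Product: 4 {[(4-iodo-2-methylbutan-2-yl)oxy]methyl}benzene
Conditions: I2, PPh3, imidazole, CH2Cl2, 0 °C → rt
Reagents that add atoms: iodine, [I][I]
Why: Appel-type iodination of a primary alcohol by SN2 displacement of the alkoxyphosphonium ion; the conditions are neutral and leave the tertiary benzyl ether untouched.

Step 4
Reactants: 5 benzyl acetoacetate (1.5 equiv); 4 {[(4-iodo-2-methylbutan-2-yl)oxy]methyl}benzene
Product: 6 benzyl 2-acetyl-5-(benzyloxy)-5-methylhexanoate (racemic)
Conditions: NaH, THF/DMF, 0 °C; then 4, 60 °C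
Reagents that add atoms: none
Why: Acetoacetic ester alkylation: the stabilised enolate displaces the unhindered primary iodide by SN2, the excess of 5 suppresses dialkylation, and the new stereocentre is formed racemic and disappears on enolisation in step 5.

Step 5
Reactants: 6 benzyl 2-acetyl-5-(benzyloxy)-5-methylhexanoate
Product: 7 benzyl 5-(benzyloxy)-5-methyl-2-{1-[(trimethylsilyl)oxy]ethylidene}hexanoate (E/Z mixture)
Conditions: Me3SiCl, Et3N, PhMe, rt, 72 h; filtration under Ar
Reagents that add atoms: chlorotrimethylsilane, C[Si](C)(C)Cl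
Why: Soft enolisation and O-silylation of the β-keto ester give the silyl enol ether; both geometric isomers lead to the same dienolate in step 6.

Step 6
Reactants: 7 benzyl 5-(benzyloxy)-5-methyl-2-{1-[(trimethylsilyl)oxy]ethylidene}hexanoate
Product: 8 (1Z)-1-(benzyloxy)-2-[3-(benzyloxy)-3-methylbutyl]-1,3-bis[(trimethylsilyl)oxy]buta-1,3-diene
Conditions: LiN(i-Pr)2, THF, −78 °C; then Me3SiCl, −78 °C → rt; used crude
Reagents that add atoms: chlorotrimethylsilane, C[Si](C)(C)Cl
Why: γ-Deprotonation of the β-silyloxy enoate gives the extended ester dienolate, which is trapped on oxygen as the ketene silyl acetal; this is the standard two-stage preparation of 1,3-bis(silyloxy)-1,3-dienes from 2-alkylacetoacetates, and the moisture-sensitive product is taken on without purification.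

Step 7
Reactants: 9 benzyloxyacetyl chloride
Product: 10 2-(benzyloxy)-N-methoxy-N-methylacetamide
Conditions: MeNHOMe·HCl, pyridine, CH2Cl2, 0 °C → rt
Reagents that add atoms: N,O-dimethylhydroxylamine hydrochloride, CNOC.Cl
Why: N-Acylation of the hydroxylamine gives the Weinreb amide; pyridine is a weak enough base that the α-alkoxy acid chloride is not diverted through its ketene.

Step 8
Reactants: 10 2-(benzyloxy)-N-methoxy-N-methylacetamide; 11 ethynyltrimethylsilane
Product: 12 1-(benzyloxy)-4-(trimethylsilyl)but-3-yn-2-one
Conditions: 11, n-BuLi, THF, −78 °C; then 10, −78 → 0 °C; cold aq. NH4Cl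
Reagents that add atoms: none
Why: Weinreb ketone synthesis: the lithium acetylide adds once, the N-methoxy chelate holds the tetrahedral intermediate until the quench, and the silyl cap keeps the liberated amine from adding to the ynone.

Step 9
Reactants: 12 1-(benzyloxy)-4-(trimethylsilyl)but-3-yn-2-one
Product: 13 1-(benzyloxy)-4-bromobut-3-yn-2-one
Conditions: N-bromosuccinimide, AgNO3 (0.1 equiv), acetone, rt, dark; used at once
Reagents that add atoms: N-bromosuccinimide, O=C1CCC(=O)N1Br
Why: Silver-catalysed bromodesilylation: monovalent silver converts the alkynylsilane into a silver acetylide, which is brominated by the N-bromo imide; the reaction is established for silylalkynes and terminal alkynes conjugated to carbonyl groups.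

Step 10
Reactants: 8 (1Z)-1-(benzyloxy)-2-[3-(benzyloxy)-3-methylbutyl]-1,3-bis[(trimethylsilyl)oxy]buta-1,3-diene (1.5 equiv); 13 1-(benzyloxy)-4-bromobut-3-yn-2-one
Product: 16 2-(benzyloxy)-1-{2-(benzyloxy)-3-[3-(benzyloxy)-3-methylbutyl]-6-bromo-4-hydroxyphenyl}ethan-1-one, via cycloadduct 14 (not isolated), via aryl silyl ether 15 (not isolated)
Conditions: PhMe, 0 → 60 °C; then pyridinium p-toluenesulfonate (cat.), CH2Cl2, rt; then MeOH, rt
Reagents that add atoms: none
Why: This is a Diels–Alder cycloaddition followed by aromatisation; the closest known reaction type is the benzannulation of 1-alkoxy-1,3-bis(silyloxy)buta-1,3-dienes with acetylenic ketones and esters to resorcinol derivatives, together with the known use of 3-bromopropiolates as dienophiles. The HOMO of 8 has its largest coefficient on the terminal CH2, which both oxygen donors feed, and the LUMO of 13 on the bromine-bearing β-carbon, so C8–C8a forms first and C5–C4a follows in a concerted but asynchronous (4+2) process or by collapse of a short-lived ion pair, giving 14. The only ring closed is ring A, a six-membered carbocycle, by intermolecular (4+2) closure across the diene termini. In 14 the doubly allylic C5 silyloxy group leaves with the proton at C8 (1,4-elimination) under the mild anhydrous acid, because siloxide is the better nucleofuge and the cation left behind is stabilised by the benzyloxy group; this aromatises ring A to 15, and methanol then cleaves the aryl silyl ether to phenol 16. The only new stereocentre is the ketal carbon C5 of 14, formed racemic without control and destroyed on aromatisation. The step needs regioselectivity, which the polarity match of the partners secures, and ring closure in preference to expulsion of bromide from C8a, which thermal conditions without Lewis acid in a non-polar solvent favour. It also needs the silyloxy and not the benzyloxy group to leave from C5; if the latter leaves in part, the free C5 phenol is benzylated in step 11 and the material converges on 17.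

Step 11
Reactants: 16 2-(benzyloxy)-1-{2-(benzyloxy)-3-[3-(benzyloxy)-3-methylbutyl]-6-bromo-4-hydroxyphenyl}ethan-1-one
Product: 17 2-(benzyloxy)-1-{2,4-bis(benzyloxy)-3-[3-(benzyloxy)-3-methylbutyl]-6-bromophenyl}ethan-1-one
Conditions: BnBr (2.5 equiv), K2CO3, DMF, 50 °C
Reagents that add atoms: benzyl bromide, BrCc1ccccc1
Why: Williamson etherification of the C7 phenol; the excess of reagent in warm DMF also benzylates a chelated C5 phenol if one is present, and carbonate is too weak a base to enolise the ketone.

Step 12
Reactants: 17 2-(benzyloxy)-1-{2,4-bis(benzyloxy)-3-[3-(benzyloxy)-3-methylbutyl]-6-bromophenyl}ethan-1-one; 18 4-(benzyloxy)benzoyl chloride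
Product: 19 2-(benzyloxy)-1-{2,4-bis(benzyloxy)-3-[3-(benzyloxy)-3-methylbutyl]-6-bromophenyl}-3-[4-(benzyloxy)phenyl]propane-1,3-dione (racemic at C3; in equilibrium with its enols)
Conditions: LiN(SiMe3)2 (2.1 equiv), THF, −78 °C; then 18 (1.05 equiv), −78 → 0 °C; aq. NH4Cl
Reagents that add atoms: none
Why: Crossed Claisen-type C-acylation of a ketone enolate with an acid chloride: only the CH2 that becomes C3 is enolisable, the enolate oxygen is shielded by the 2,6-disubstituted aryl ring so that attack through carbon is favoured, and the second equivalent of base takes up the more acidic diketone. The stereocentre is formed racemic and is lost in step 13.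

Step 13
Reactants: 19 2-(benzyloxy)-1-{2,4-bis(benzyloxy)-3-[3-(benzyloxy)-3-methylbutyl]-6-bromophenyl}-3-[4-(benzyloxy)phenyl]propane-1,3-dione
Product: 20 3,5,7-tris(benzyloxy)-2-[4-(benzyloxy)phenyl]-6-[3-(benzyloxy)-3-methylbutyl]-4H-chromen-4-one
Conditions: CuI (10 mol %), 1,10-phenanthroline (20 mol %), K2CO3, DMF, 100 °C
Reagents that add atoms: none
Why: Intramolecular Ullmann-type C–O coupling: the enolate oxygen of the aroyl carbonyl displaces bromide at C8a under monovalent copper catalysis and closes the six-membered pyranone. The ortho carbonyl activates the C–Br bond and both benzyloxy groups are meta to it, so they do not deactivate it.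

Step 14
Reactants: 20 3,5,7-tris(benzyloxy)-2-[4-(benzyloxy)phenyl]-6-[3-(benzyloxy)-3-methylbutyl]-4H-chromen-4-one
Product: 21 3,5,7-trihydroxy-6-(3-hydroxy-3-methylbutyl)-2-(4-hydroxyphenyl)-4H-chromen-4-one
Conditions: H2 (1 atm), Pd(OH)2/C, EtOAc/MeOH, rt
Reagents that add atoms: none
Why: Catalytic hydrogenolysis of the four aryl/enol benzyl ethers and the tertiary alkyl benzyl ether under neutral conditions, so that the tertiary alcohol neither cyclises onto a phenol nor dehydrates; the tetrasubstituted C2–C3 bond of the vinylogous ester should resist reduction.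

## Compound list

1 | 3-methylbutane-1,3-diol | CC(C)(O)CCO | starting material
2 | 4,4-dimethyl-2-phenyl-1,3-dioxane (racemic) | CC1(C)CCOC(c2ccccc2)O1 | intermediate
3 | 3-(benzyloxy)-3-methylbutan-1-ol | CC(C)(CCO)OCc1ccccc1 | intermediate
4 | {[(4-iodo-2-methylbutan-2-yl)oxy]methyl}benzene | CC(C)(CCI)OCc1ccccc1 | intermediate
5 | benzyl acetoacetate (benzyl 3-oxobutanoate) | CC(=O)CC(=O)OCc1ccccc1 | starting material
6 | benzyl 2-acetyl-5-(benzyloxy)-5-methylhexanoate (racemic) | CC(=O)C(CCC(C)(C)OCc1ccccc1)C(=O)OCc1ccccc1 | intermediate
7 | benzyl 5-(benzyloxy)-5-methyl-2-{1-[(trimethylsilyl)oxy]ethylidene}hexanoate (E/Z mixture) | CC(O[Si](C)(C)C)=C(CCC(C)(C)OCc1ccccc1)C(=O)OCc1ccccc1 | intermediate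
8 | (1Z)-1-(benzyloxy)-2-[3-(benzyloxy)-3-methylbutyl]-1,3-bis[(trimethylsilyl)oxy]buta-1,3-diene | C=C(O[Si](C)(C)C)/C(CCC(C)(C)OCc1ccccc1)=C(/OCc1ccccc1)O[Si](C)(C)C | intermediate
9 | benzyloxyacetyl chloride | O=C(Cl)COCc1ccccc1 | starting material
10 | 2-(benzyloxy)-N-methoxy-N-methylacetamide | CON(C)C(=O)COCc1ccccc1 | intermediate
11 | ethynyltrimethylsilane | C#C[Si](C)(C)C | starting material
12 | 1-(benzyloxy)-4-(trimethylsilyl)but-3-yn-2-one | O=C(COCc1ccccc1)C#C[Si](C)(C)C | intermediate
13 | 1-(benzyloxy)-4-bromobut-3-yn-2-one | O=C(COCc1ccccc1)C#CBr | intermediate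
14 | 2-(benzyloxy)-1-{6-(benzyloxy)-5-[3-(benzyloxy)-3-methylbutyl]-2-bromo-4,6-bis[(trimethylsilyl)oxy]cyclohexa-1,4-dien-1-yl}ethan-1-one (racemic) | O=C(COCc1ccccc1)C1=C(Br)CC(O[Si](C)(C)C)=C(CCC(C)(C)OCc2ccccc2)C1(OCc1ccccc1)O[Si](C)(C)C | intermediate
15 | 2-(benzyloxy)-1-{2-(benzyloxy)-3-[3-(benzyloxy)-3-methylbutyl]-6-bromo-4-[(trimethylsilyl)oxy]phenyl}ethan-1-one | O=C(COCc1ccccc1)c1c(Br)cc(O[Si](C)(C)C)c(CCC(C)(C)OCc2ccccc2)c1OCc1ccccc1 | intermediate
16 | 2-(benzyloxy)-1-{2-(benzyloxy)-3-[3-(benzyloxy)-3-methylbutyl]-6-bromo-4-hydroxyphenyl}ethan-1-one | O=C(COCc1ccccc1)c1c(Br)cc(O)c(CCC(C)(C)OCc2ccccc2)c1OCc1ccccc1 | intermediate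
17 | 2-(benzyloxy)-1-{2,4-bis(benzyloxy)-3-[3-(benzyloxy)-3-methylbutyl]-6-bromophenyl}ethan-1-one | O=C(COCc1ccccc1)c1c(Br)cc(OCc2ccccc2)c(CCC(C)(C)OCc2ccccc2)c1OCc1ccccc1 | intermediate
18 | 4-(benzyloxy)benzoyl chloride | O=C(Cl)c1ccc(OCc2ccccc2)cc1 | starting material
19 | 2-(benzyloxy)-1-{2,4-bis(benzyloxy)-3-[3-(benzyloxy)-3-methylbutyl]-6-bromophenyl}-3-[4-(benzyloxy)phenyl]propane-1,3-dione (racemic) | O=C(c1ccc(OCc2ccccc2)cc1)C(OCc1ccccc1)C(=O)c1c(Br)cc(OCc2ccccc2)c(CCC(C)(C)OCc2ccccc2)c1OCc1ccccc1 | intermediate
20 | 3,5,7-tris(benzyloxy)-2-[4-(benzyloxy)phenyl]-6-[3-(benzyloxy)-3-methylbutyl]-4H-chromen-4-one | O=c1c(OCc2ccccc2)c(-c2ccc(OCc3ccccc3)cc2)oc2cc(OCc3ccccc3)c(CCC(C)(C)OCc3ccccc3)c(OCc3ccccc3)c12 | intermediate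
21 | 3,5,7-trihydroxy-6-(3-hydroxy-3-methylbutyl)-2-(4-hydroxyphenyl)-4H-chromen-4-one | CC(C)(O)CCc1c(O)cc2oc(-c3ccc(O)cc3)c(O)c(=O)c2c1O | target

## Step count and least certain steps

Total step count: 14. Longest linear sequence: 11 steps (steps 1–6, then 10–14); the bromoynone branch (steps 7–9) joins at step 10.

**Step 10 (key step).** The most likely failure is that, once the C8–C8a bond has begun to form, bromide is expelled from C8a (conjugate addition–elimination) faster than the C5–C4a bond closes. The electrophilic bromoynone may also be consumed by silyl transfer and oligomerisation before it meets the diene. Partial loss of the benzyloxy group in place of the silyloxy group on aromatisation is not a failure, because step 11 corrects it.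

The fallback gives up the cycloaddition and reaches 17 from iodide 4 by substitution of a symmetric arene whose two free ring positions are equivalent, so regiochemistry is again fixed by structure. Iodide 4 would be converted (Zn dust, LiCl, THF) into [3-(benzyloxy)-3-methylbutyl](iodo)zinc F1. Commercial 5-bromobenzene-1,3-diol would be iodinated between its hydroxyl groups (iodine, NaHCO3, water) to 5-bromo-2-iodobenzene-1,3-diol F2 and benzylated (benzyl bromide, K2CO3, DMF) to 1,3-bis(benzyloxy)-5-bromo-2-iodobenzene F3. Negishi coupling of F1 with F3 (Pd(OAc)2, 2-dicyclohexylphosphino-2',6'-dimethoxybiphenyl, THF), in which zerovalent palladium inserts into the C–I bond before the C–Br bond, would give 1,3-bis(benzyloxy)-2-[3-(benzyloxy)-3-methylbutyl]-5-bromobenzene F4. Iodination at one of its two equivalent, doubly activated positions (N-iodosuccinimide, cat. CF3CO2H, MeCN) would give 1,3-bis(benzyloxy)-2-[3-(benzyloxy)-3-methylbutyl]-5-bromo-4-iodobenzene F5. Selective iodine–magnesium exchange (i-PrMgCl·LiCl, THF, −40 °C) would give {2,4-bis(benzyloxy)-3-[3-(benzyloxy)-3-methylbutyl]-6-bromophenyl}magnesium chloride F6, and acylation of F6 with Weinreb amide 10 would give 17, where the fallback rejoins the route.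

**Step 13.** The enolate of the 2-alkoxy-1,3-diketone may suffer retro-Claisen cleavage by carbonate and traces of water at the temperature the hindered C–Br bond needs for insertion of copper, or bromine may be lost reductively.

The fallback sets out from 17 and returns at 20 by the Baker–Venkataraman route, which first turns the bromide into a phenol. Miyaura borylation of 17 (bis(pinacolato)diboron, PdCl2(dppf), KOAc, dioxane, 80 °C) would give 2-(benzyloxy)-1-{2,4-bis(benzyloxy)-3-[3-(benzyloxy)-3-methylbutyl]-6-(4,4,5,5-tetramethyl-1,3,2-dioxaborolan-2-yl)phenyl}ethan-1-one F7. Oxidation (NaBO3, THF/water) would give 2-(benzyloxy)-1-{2,4-bis(benzyloxy)-3-[3-(benzyloxy)-3-methylbutyl]-6-hydroxyphenyl}ethan-1-one F8. Acylation with 18 (pyridine, 4-(dimethylamino)pyridine) would give 3,5-bis(benzyloxy)-2-[(benzyloxy)acetyl]-4-[3-(benzyloxy)-3-methylbutyl]phenyl 4-(benzyloxy)benzoate F9. Acyl transfer with LiN(SiMe3)2 in THF would give 2-(benzyloxy)-1-{2,4-bis(benzyloxy)-3-[3-(benzyloxy)-3-methylbutyl]-6-hydroxyphenyl}-3-[4-(benzyloxy)phenyl]propane-1,3-dione F10, and cyclodehydration (pyridinium p-toluenesulfonate, PhMe, 60 °C) would close ring C to 20. Since C5 is an ether and only C8a carries a free hydroxyl, the closure can take one course only.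

**Step 12.** The enolate may be acylated on oxygen to an enol ester, or the product enolate may be acylated a second time.

The fallback sets out from 17 and returns at 19 by replacing the acid chloride with an aldehyde, which can only react at carbon. The lithium enolate of 17 (LiN(SiMe3)2, THF, −78 °C) would add to commercial 4-(benzyloxy)benzaldehyde to give 2-(benzyloxy)-1-{2,4-bis(benzyloxy)-3-[3-(benzyloxy)-3-methylbutyl]-6-bromophenyl}-3-[4-(benzyloxy)phenyl]-3-hydroxypropan-1-one F11 as a mixture of racemic diastereomers. Oxidation of the benzylic carbinol with Dess–Martin periodinane (NaHCO3, CH2Cl2) would give 19.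

**Step 9.** Silver-mediated desilylation of an electron-poor alkynylsilane may be slow, while the bromoynone, once formed, can add succinimide or water at the β-carbon or polymerise on concentration.

The fallback sets out from 12 and returns at 13 by brominating at the alcohol oxidation level and oxidising last. Reduction of 12 (NaBH4, CeCl3, MeOH, −20 °C) would give 1-(benzyloxy)-4-(trimethylsilyl)but-3-yn-2-ol F12 (racemic). Bromodesilylation (N-bromosuccinimide, AgNO3 cat., acetone) would give 1-(benzyloxy)-4-bromobut-3-yn-2-ol F13 (racemic), a propargylic alcohol that is no Michael acceptor. Oxidation with Dess–Martin periodinane in CH2Cl2 would release 13 in the last operation, as a solution that is filtered and used directly in step 10.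

## Further compounds

F1 | step 10 | [3-(benzyloxy)-3-methylbutyl](iodo)zinc | CC(C)(CC[Zn]I)OCc1ccccc1
F2 | step 10 | 5-bromo-2-iodobenzene-1,3-diol | Oc1cc(Br)cc(O)c1I
F3 | step 10 | 1,3-bis(benzyloxy)-5-bromo-2-iodobenzene | Brc1cc(OCc2ccccc2)c(I)c(OCc2ccccc2)c1
F4 | step 10 | 1,3-bis(benzyloxy)-2-[3-(benzyloxy)-3-methylbutyl]-5-bromobenzene | CC(C)(CCc1c(OCc2ccccc2)cc(Br)cc1OCc1ccccc1)OCc1ccccc1
F5 | step 10 | 1,3-bis(benzyloxy)-2-[3-(benzyloxy)-3-methylbutyl]-5-bromo-4-iodobenzene | Ic1c(Br)cc(OCc2ccccc2)c(CCC(C)(C)OCc2ccccc2)c1OCc1ccccc1
F6 | step 10 | {2,4-bis(benzyloxy)-3-[3-(benzyloxy)-3-methylbutyl]-6-bromophenyl}magnesium chloride | Cl[Mg]c1c(Br)cc(OCc2ccccc2)c(CCC(C)(C)OCc2ccccc2)c1OCc1ccccc1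
F7 | step 13 | 2-(benzyloxy)-1-{2,4-bis(benzyloxy)-3-[3-(benzyloxy)-3-methylbutyl]-6-(4,4,5,5-tetramethyl-1,3,2-dioxaborolan-2-yl)phenyl}ethan-1-one | O=C(COCc1ccccc1)c1c(B2OC(C)(C)C(C)(C)O2)cc(OCc2ccccc2)c(CCC(C)(C)OCc2ccccc2)c1OCc1ccccc1
F8 | step 13 | 2-(benzyloxy)-1-{2,4-bis(benzyloxy)-3-[3-(benzyloxy)-3-methylbutyl]-6-hydroxyphenyl}ethan-1-one | O=C(COCc1ccccc1)c1c(O)cc(OCc2ccccc2)c(CCC(C)(C)OCc2ccccc2)c1OCc1ccccc1
F9 | step 13 | 3,5-bis(benzyloxy)-2-[(benzyloxy)acetyl]-4-[3-(benzyloxy)-3-methylbutyl]phenyl 4-(benzyloxy)benzoate | O=C(COCc1ccccc1)c1c(OC(=O)c2ccc(OCc3ccccc3)cc2)cc(OCc2ccccc2)c(CCC(C)(C)OCc2ccccc2)c1OCc1ccccc1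
F10 | step 13 | 2-(benzyloxy)-1-{2,4-bis(benzyloxy)-3-[3-(benzyloxy)-3-methylbutyl]-6-hydroxyphenyl}-3-[4-(benzyloxy)phenyl]propane-1,3-dione | O=C(c1ccc(OCc2ccccc2)cc1)C(OCc1ccccc1)C(=O)c1c(O)cc(OCc2ccccc2)c(CCC(C)(C)OCc2ccccc2)c1OCc1ccccc1
F11 | step 12 | 2-(benzyloxy)-1-{2,4-bis(benzyloxy)-3-[3-(benzyloxy)-3-methylbutyl]-6-bromophenyl}-3-[4-(benzyloxy)phenyl]-3-hydroxypropan-1-one (racemic diastereomers) | OC(c1ccc(OCc2ccccc2)cc1)C(OCc1ccccc1)C(=O)c1c(Br)cc(OCc2ccccc2)c(CCC(C)(C)OCc2ccccc2)c1OCc1ccccc1
F12 | step 9 | 1-(benzyloxy)-4-(trimethylsilyl)but-3-yn-2-ol (racemic) | OC(COCc1ccccc1)C#C[Si](C)(C)C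
F13 | step 9 | 1-(benzyloxy)-4-bromobut-3-yn-2-ol (racemic) | OC(COCc1ccccc1)C#CBr
A1 | alternative 1 | (Z)-2-(benzyloxy)-3-[4-(benzyloxy)phenyl]-1-{2,4-bis(benzyloxy)-3-[3-(benzyloxy)-3-methylbutyl]-6-hydroxyphenyl}prop-2-en-1-one | O=C(/C(OCc1ccccc1)=C/c1ccc(OCc2ccccc2)cc1)c1c(O)cc(OCc2ccccc2)c(CCC(C)(C)OCc2ccccc2)c1OCc1ccccc1
A2 | alternative 1 | 3,5-bis(benzyloxy)-4-[3-(benzyloxy)-3-methylbutyl]-2-(trimethylsilyl)phenyl trifluoromethanesulfonate | C[Si](C)(C)c1c(OS(=O)(=O)C(F)(F)F)cc(OCc2ccccc2)c(CCC(C)(C)OCc2ccccc2)c1OCc1ccccc1
A3 | alternative 1 | (2Z)-2-(benzyloxy)-3-[4-(benzyloxy)phenyl]prop-2-enoic acid | OC(=O)/C(OCc1ccccc1)=C/c1ccc(OCc2ccccc2)cc1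
A4 | alternative 2 | 3-(benzyloxy)-2-[4-(benzyloxy)phenyl]-6-[3-(benzyloxy)-3-methylbutyl]-5-hydroxy-7-[(triisopropylsilyl)oxy]-4H-chromen-4-one | CC(C)[Si](Oc1cc2oc(-c3ccc(OCc4ccccc4)cc3)c(OCc3ccccc3)c(=O)c2c(O)c1CCC(C)(C)OCc1ccccc1)(C(C)C)C(C)C
A5 | alternative 2 | 5-(benzyloxy)-6-[4-(benzyloxy)phenyl]-2-(diazoacetyl)-4H-pyran-4-one | [N-]=[N+]=CC(=O)c1cc(=O)c(OCc2ccccc2)c(-c2ccc(OCc3ccccc3)cc2)o1
A6 | alternative 2 | {[5-(benzyloxy)-5-methylhex-1-yn-1-yl]oxy}tri(propan-2-yl)silane | CC(C)[Si](OC#CCCC(C)(C)OCc1ccccc1)(C(C)C)C(C)C
A7 | alternative 3 | trans-5,7-bis(benzyloxy)-2-[4-(benzyloxy)phenyl]-6-[3-(benzyloxy)-3-methylbutyl]-3-hydroxy-2,3-dihydro-4H-chromen-4-one (racemic; 2R,3R enantiomer drawn) | O=C1c2c(OCc3ccccc3)c(CCC(C)(C)OCc3ccccc3)c(OCc3ccccc3)cc2O[C@H](c2ccc(OCc3ccccc3)cc2)[C@H]1O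
A8 | alternative 3 | 2-{3,5-bis(benzyloxy)-4-[3-(benzyloxy)-3-methylbutyl]-2-formylphenoxy}-2-[4-(benzyloxy)phenyl]acetaldehyde (racemic) | O=CC(Oc1cc(OCc2ccccc2)c(CCC(C)(C)OCc2ccccc2)c(OCc2ccccc2)c1C=O)c1ccc(OCc2ccccc2)cc1
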